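**Retrosynthetic overview**

- Feature: the 2-alkylfuran (ring O1, C2–C5, which are C24–C27 of the C27 chain counted from the carboxyl carbon) is a terminal (E)-buta-1,3-dienyl group plus one oxygen atom. The 5,7-diyne and the acid are bystanders.
- Furan ⇒ 3-alkyl-3,6-dihydro-1,2-dioxine (amine-induced peroxide opening, cyclodehydration) ⇒ (24E)-24,26-dien-5,7-diynoic acid + O2 (singlet-oxygen [4+2], forming C24–O and C27–O).
- C6–C7 ⇒ Cadiot–Chodkiewicz coupling of a C21 dienyne with 6-bromohex-5-ynoic acid; C8–C9 ⇒ acetylide + primary chloride.
- C23–C24 and the E-diene ⇒ α-alkylation of 3-sulfolene with 1-chloro-15-iodopentadecane (from pentadecanolide), then SO2 extrusion.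
- Ring order: sulfolene ring (temporary, opened in step 6) → six-membered peroxide ring (step 10) → furan, the only ring of the target (step 11).

Key step: step 10

Remark: the target has no stereocentre, so the route only has to deliver the E geometry at C24=C25 of compound 12; the peroxide 13 is carried as a racemate.

**Route**

Step 1
Reactants: 1 pentadecanolide (oxacyclohexadecan-2-one)
Product: 2 methyl 15-hydroxypentadecanoate
Conditions: MeOH, H2SO4 (cat.), reflux; NaHCO3 before concentration
Reagents that add atoms: methanol, CO
Why: Acid-catalysed transesterification (methanolysis) in a large excess of methanol opens the strain-free 16-membered lactone to the hydroxy ester and so differentiates the two chain ends at the outset.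

Step 2
Reactants: 2 methyl 15-hydroxypentadecanoate
Product: 3 methyl 15-chloropentadecanoate
Conditions: SOCl2, pyridine (cat.), toluene, 80 °C
Reagents that add atoms: thionyl chloride, O=S(Cl)Cl
Why: Deoxychlorination of a primary alcohol through its chlorosulfite (Darzens conditions), to which the methyl ester is inert.

Step 3
Reactants: 3 methyl 15-chloropentadecanoate
Product: 4 15-chloropentadecan-1-ol
Conditions: LiAlH4, THF, 0 °C, short reaction time; aqueous NaOH work-up
Reagents that add atoms: none
Why: Hydride reduction of the ester to the primary alcohol with LiAlH4 at 0 °C, conditions under which a primary alkyl chloride is not reduced.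

Step 4
Reactants: 4 15-chloropentadecan-1-ol
Product: 5 1-chloro-15-iodopentadecane
Conditions: I2, PPh3, imidazole, CH2Cl2, 0 °C to rt
Reagents that add atoms: iodine, II
Why: Garegg–Samuelsson (Appel-type) iodination through the alkoxyphosphonium iodide and SN2 displacement, which leaves the chloride untouched and creates an iodide/chloride pair of very different SN2 reactivity.

Step 5
Reactants: 5 1-chloro-15-iodopentadecane; 6 3-sulfolene (2,5-dihydrothiophene 1,1-dioxide, 2 equiv)
Product: 7 2-(15-chloropentadecyl)-2,5-dihydrothiophene 1,1-dioxide (racemic)
Conditions: LiN(SiMe3)2 (1.5 equiv) added to 5 + 6, THF/HMPA (DMPU as substitute), −78 °C, dilute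
Reagents that add atoms: none
Why: α-Alkylation of the 3-sulfolene carbanion, generated in the presence of the electrophile so that it is trapped before it can ring-open, is an SN2 reaction that takes place at the iodide far faster than at the chloride, and the new ring stereocentre forms racemic and is destroyed in step 6.

Step 6
Reactants: 7 2-(15-chloropentadecyl)-2,5-dihydrothiophene 1,1-dioxide
Product: 8 (3E)-19-chlorononadeca-1,3-diene
Conditions: toluene, pyridine (cat.), BHT (cat.), reflux (110 °C), N2 sweep
Reagents that add atoms: none
Why: Thermal cheletropic extrusion of SO2 from the 2-alkyl-3-sulfolene is disrotatory with the alkyl group turning outward, so the (E)-1-substituted buta-1,3-diene should form stereospecifically.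

Step 7
Reactants: 8 (3E)-19-chlorononadeca-1,3-diene
Product: 9 (18E)-henicosa-18,20-dien-1-yne
Conditions: LiC≡CH·H2NCH2CH2NH2 (2.5 equiv), NaI (cat.), DMSO/THF, rt to 35 °C
Reagents that add atoms: lithium acetylide–ethylenediamine complex, [Li+].[C-]#C.NCCN
Why: SN2 alkylation of lithium acetylide by the primary chloride in DMSO, helped by in situ Finkelstein exchange with iodide, under conditions not basic enough to isomerise the unactivated conjugated diene.

Step 8
Reactants: 10 hex-5-ynoic acid
Product: 11 6-bromohex-5-ynoic acid
Conditions: Br2, KOH, H2O, 0 °C; then cold dilute HCl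
Reagents that add atoms: bromine, BrBr
Why: Hypobromite bromination of the terminal alkyne C–H (Straus conditions) in strongly alkaline water keeps the carboxylate a spectator and avoids the halo-enol-lactonisation that electrophilic bromine sources with silver salts can cause.

Step 9
Reactants: 9 (18E)-henicosa-18,20-dien-1-yne; 11 6-bromohex-5-ynoic acid (1.2 equiv, added slowly)
Product: 12 (24E)-heptacosa-24,26-dien-5,7-diynoic acid
Conditions: CuCl (10 mol %), NH2OH·HCl, n-BuNH2 (30% aq.), MeOH/THF, 0 °C to rt; then 1 M HCl; product kept in solution and away from UV light
Reagents that add atoms: none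
Why: Cadiot–Chodkiewicz coupling of the copper acetylide of 9 with the 1-bromoalkyne forms the C6–C7 bond of the unsymmetrical diyne, with hydroxylamine keeping copper monovalent to suppress homocoupling and the acid carried as its ammonium salt.

Step 10
Reactants: 12 (24E)-heptacosa-24,26-dien-5,7-diynoic acid
Product: 13 23-(3,6-dihydro-1,2-dioxin-3-yl)tricosa-5,7-diynoic acid (racemic)
Conditions: O2, 5,10,15,20-tetraphenylporphyrin (1 mol %), hν (white LED, λ > 400 nm filter), CH2Cl2 (0.02 M), 0 °C; stopped at full conversion of 12, Ar purge, kept dark and cold
Reagents that add atoms: dioxygen, O=O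
Why: The porphyrin triplet transfers its energy to ground-state O2, and the singlet oxygen so formed adds in a concerted suprafacial [4+2] cycloaddition across C24 and C27 of the s-cis conformer of the diene, the closest known reaction type being the dye-sensitised photooxygenation of (E)-1-alkylbuta-1,3-dienes such as (E)-penta-1,3-diene to 3-alkyl-3,6-dihydro-1,2-dioxines. The six-membered peroxide ring is closed by this intermolecular cycloaddition itself, both C–O bonds (C24–O and C27–O) being made in one event and the C25=C26 double bond remaining in the ring. The single new stereocentre (C24, ring C3) has no controlling element and forms as the racemate, which does not matter because it becomes an sp2 furan carbon in step 11. The step needs [4+2] to win over the ene reaction at the C23 hydrogens and the diene to react in preference to the diyne and the acid: the E geometry from step 6 keeps the s-cis conformer accessible and offers only a poorly ene-active 1,2-disubstituted olefin, the terminal vinyl group has no allylic sp3 hydrogen, and the electron-poor sp carbons and the carboxyl group do not react with this electrophilic oxidant. Irradiation above 400 nm avoids direct excitation of the diyne, and the light is switched off at full conversion so that no furan, itself a singlet-oxygen substrate, is ever present under oxidising conditions.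

Step 11
Reactants: 13 23-(3,6-dihydro-1,2-dioxin-3-yl)tricosa-5,7-diynoic acid
Product: 16 23-(furan-2-yl)tricosa-5,7-diynoic acid (target), via cis-hydroxy enal 14 (not isolated), via dihydrofuranol 15 (not isolated)
Conditions: Et3N (3 equiv), CH2Cl2, Ar, dark, 0 °C to rt; then 0.5 M HCl wash; PPTS (cat.), MgSO4, CH2Cl2, rt
Reagents that add atoms: none
Why: Kornblum–DeLaMare rearrangement (the amine removes the less hindered C27–H next to the peroxide oxygen and the O–O bond breaks to give the cis-4-hydroxy enal), followed by lactol closure and acid-catalysed aromatising dehydration, should give the furan, and the minor deprotonation at C24 leads through the cis-hydroxy enone to the same furan.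

**Compound list**

1 | pentadecanolide (oxacyclohexadecan-2-one) | O=C1CCCCCCCCCCCCCCO1 | starting material
2 | methyl 15-hydroxypentadecanoate | COC(=O)CCCCCCCCCCCCCCO | intermediate
3 | methyl 15-chloropentadecanoate | COC(=O)CCCCCCCCCCCCCCCl | intermediate
4 | 15-chloropentadecan-1-ol | OCCCCCCCCCCCCCCCCl | intermediate
5 | 1-chloro-15-iodopentadecane | ICCCCCCCCCCCCCCCCl | intermediate
6 | 3-sulfolene (2,5-dihydrothiophene 1,1-dioxide) | O=S1(=O)CC=CC1 | starting material
7 | 2-(15-chloropentadecyl)-2,5-dihydrothiophene 1,1-dioxide (racemic) | O=S1(=O)CC=CC1CCCCCCCCCCCCCCCCl | intermediate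
8 | (3E)-19-chlorononadeca-1,3-diene | C=C/C=C/CCCCCCCCCCCCCCCCl | intermediate
9 | (18E)-henicosa-18,20-dien-1-yne | C#CCCCCCCCCCCCCCCC/C=C/C=C | intermediate
10 | hex-5-ynoic acid | OC(=O)CCCC#C | starting material
11 | 6-bromohex-5-ynoic acid | OC(=O)CCCC#CBr | intermediate
12 | (24E)-heptacosa-24,26-dien-5,7-diynoic acid | OC(=O)CCCC#CC#CCCCCCCCCCCCCCCC/C=C/C=C | intermediate
13 | 23-(3,6-dihydro-1,2-dioxin-3-yl)tricosa-5,7-diynoic acid (racemic) | OC(=O)CCCC#CC#CCCCCCCCCCCCCCCCC1C=CCOO1 | intermediate
14 | (25Z)-24-hydroxy-27-oxoheptacos-25-ene-5,7-diynoic acid (racemic, not isolated) | OC(=O)CCCC#CC#CCCCCCCCCCCCCCCCC(O)/C=C\C=O | intermediate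
15 | 23-(5-hydroxy-2,5-dihydrofuran-2-yl)tricosa-5,7-diynoic acid (diastereomer mixture, not isolated) | OC(=O)CCCC#CC#CCCCCCCCCCCCCCCCC1C=CC(O)O1 | intermediate
16 | 23-(furan-2-yl)tricosa-5,7-diynoic acid | O=C(O)CCCC#CC#CCCCCCCCCCCCCCCCc1ccco1 | target

**Count**

Total steps: 11. Longest linear sequence: 10 (steps 1–7, 9, 10, 11 from pentadecanolide).

**Steps most likely to fail, with fallbacks**

Step 10. The cycloaddition to an open-chain diene is slow, so the sensitiser may bleach, the ene pathway at C23–H or light-induced reaction of the diyne may compete, and the peroxide may decompose on long irradiation. The fallback gives up the oxygenation and brings the ring in as furan itself. It sets out from 5: furan is lithiated (n-BuLi, THF, 0 °C) and the 2-furyllithium is alkylated at the iodide end of 5 (THF/DMPU, −20 °C to rt) to give 2-(15-chloropentadecyl)furan F1. Displacement of the chloride with LiC≡CH·H2NCH2CH2NH2 and NaI (cat.) in DMSO/THF should give 2-(heptadec-16-yn-1-yl)furan F2. Cadiot–Chodkiewicz coupling of F2 with 11 under the conditions of step 9 comes back to the route at the target 16.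

Step 5. A second alkylation of the product, ring-opening of the sulfolenyl anion before it is trapped, or crystallisation of the waxy iodide at −78 °C may leave conversion low. The fallback builds the E-diene by hydrometalation and cross-coupling. It sets out from 5: lithium (trimethylsilyl)acetylide in THF/DMPU displaces only the iodide to give (17-chloroheptadec-1-yn-1-yl)trimethylsilane F3, and K2CO3 in MeOH removes the silyl group to give 17-chloroheptadec-1-yne F4. Hydrozirconation of F4 with Cp2Zr(H)Cl (THF, rt) gives the (E)-alkenylzirconocene, which is coupled with vinyl bromide using Pd(PPh3)4 (zerovalent palladium, cat.) and ZnCl2. This comes back to the route at 8.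

Step 11. The lactol may dehydrate incompletely, the amine may isomerise the hydroxy enal to the saturated keto aldehyde, or the furan may degrade during the acidic finish. The fallback separates peroxide cleavage from ring formation. It sets out from 13: thiourea in MeOH/CH2Cl2 at rt reduces the O–O bond to give (25Z)-24,27-dihydroxyheptacos-25-ene-5,7-diynoic acid F5. Pyridinium chlorochromate (C5H5NH[CrO3Cl]) in CH2Cl2 then oxidises one allylic alcohol, and the cis-hydroxy carbonyl compound cyclises and loses water in the mildly acidic medium, the known oxidative cyclisation of cis-2-ene-1,4-diols to furans. This comes back to the route at 16.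

**Further compounds**

F1 | step 10 | 2-(15-chloropentadecyl)furan | ClCCCCCCCCCCCCCCCc1ccco1
F2 | step 10 | 2-(heptadec-16-yn-1-yl)furan | C#CCCCCCCCCCCCCCCCc1ccco1
F3 | step 5 | (17-chloroheptadec-1-yn-1-yl)trimethylsilane | C[Si](C)(C)C#CCCCCCCCCCCCCCCCCl
F4 | step 5 | 17-chloroheptadec-1-yne | C#CCCCCCCCCCCCCCCCCl
F5 | step 11 | (25Z)-24,27-dihydroxyheptacos-25-ene-5,7-diynoic acid (racemic) | OC(=O)CCCC#CC#CCCCCCCCCCCCCCCCC(O)/C=C\CO
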